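**Retrosynthetic overview**
- The oxirane is the only ring and is made last: both C–O bonds come from catalyst-controlled epoxidation of the 4Z alkene of the unprotected (2E,4Z)-dienedioic acid.
- The 12-hydroxy-13-(hydroxymethyl) acid terminus comes from a C12 aldehyde, methyl acrylate and B2pin2 (new copper-catalysed borylative aldol, then C–B to C–O oxidation).
- The (2E,4Z)-dienoate comes from a chiral C6–C12 alkyl bromide, propyne and methyl but-2-ynoate (one-pot double carbocupration).
- The bromide comes from (R)-3-bromo-2-methylpropan-1-ol (C7 from the chiral pool) and the Grignard reagent of 2-(3-chloropropyl)-1,3-dioxolane.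

Assumption: (R)-3-bromo-2-methylpropan-1-ol, both antipodes of the ferrocenyl bisphosphine and the L-series Shi ketone are taken as purchasable; the ligand antipode that gives 12S,13R is fixed in the first run of step 5.

**Route**

Step 1
Reactants: 1 (R)-3-bromo-2-methylpropan-1-ol; 2 2-(3-chloropropyl)-1,3-dioxolane
Product: 5 (2S)-6-(1,3-dioxolan-2-yl)-2-methylhexan-1-ol, via Grignard reagent 3 (not isolated), via chloromagnesium alkoxide 4 (not isolated)
Conditions: 2, Mg turnings, THF, 50 °C (gives 3); 1, MeMgCl (1.0 equiv), THF, −30 °C (gives 4); then 3 (1.4 equiv), Li2CuCl4 (3 mol %), −30 → 20 °C; aq NH4Cl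
Reagents that add atoms: none
Why: Kochi-type Li2CuCl4-catalysed alkyl–alkyl cross-coupling of a primary Grignard reagent with the primary bromide of the pre-formed magnesium alkoxide, in which no bond to the stereocentre is touched, so C7 comes intact from the chiral pool (the descriptor changes from R to S only through the priority change).

Step 2
Reactants: 5 (2S)-6-(1,3-dioxolan-2-yl)-2-methylhexan-1-ol
Product: 6 2-[(5S)-6-bromo-5-methylhexyl]-1,3-dioxolane
Conditions: CBr4, PPh3, 2,6-lutidine (0.2 equiv), CH2Cl2, 0 °C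
Reagents that add atoms: carbon tetrabromide, BrC(Br)(Br)Br
Why: Appel bromination of the primary alcohol under buffered, acid-free conditions that leave the dioxolane and the neighbouring stereocentre untouched.

Step 3
Reactants: 6 2-[(5S)-6-bromo-5-methylhexyl]-1,3-dioxolane; 7 propyne; 8 methyl but-2-ynoate
Product: 13 methyl (2E,4Z,7S)-11-(1,3-dioxolan-2-yl)-3,5,7-trimethylundeca-2,4-dienoate, via Grignard reagent 9 (not isolated), via alkylcopper 10 (not isolated), via alkenylcopper 11 (not isolated), via cuprio dienoate 12 (not isolated)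
Conditions: Mg, Et2O, 35 °C; CuBr·SMe2 (1.0 equiv), Et2O/Me2S, −45 °C; propyne (3 equiv), −25 °C, 3 h; methyl but-2-ynoate (0.95 equiv), THF, −78 → −40 °C; NH4Cl/MeOH at −78 °C
Reagents that add atoms: none
Why: Normant carbocupration adds the alkylcopper syn across propyne with copper on the terminal carbon (chain cis to copper, hence 4Z), and the alkenylcopper then adds syn across the ynoate (conjugate carbocupration) so that cold protonation with retention gives 2E, both alkene geometries being set here while C7 is untouched.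

Step 4
Reactants: 13 methyl (2E,4Z,7S)-11-(1,3-dioxolan-2-yl)-3,5,7-trimethylundeca-2,4-dienoate
Product: 14 methyl (2E,4Z,7S)-3,5,7-trimethyl-12-oxododeca-2,4-dienoate
Conditions: 1 M HCl, THF, 40 °C
Reagents that add atoms: water, O
Why: Acid-catalysed acetal hydrolysis, to which the conjugated methyl ester and the diene geometry are inert under dilute acid at this temperature.

Step 5
Reactants: 14 methyl (2E,4Z,7S)-3,5,7-trimethyl-12-oxododeca-2,4-dienoate; 15 methyl acrylate; 16 bis(pinacolato)diboron
Product: 18 dimethyl (2E,4Z,7S,12S,13R)-12-hydroxy-13-(hydroxymethyl)-3,5,7-trimethyltetradeca-2,4-dienedioate, via bis-boryl aldolate 17 (not isolated)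
Conditions: CuCl (5 mol %), Josiphos SL-J001 [1-[2-(diphenylphosphino)ferrocenyl]ethyldicyclohexylphosphine, 6 mol %, antipode giving the 12S,13R aldol], NaOtBu (10 mol %), B2pin2 (1.2 equiv), methyl acrylate (1.5 equiv, slow addition), THF, −20 °C; then NaBO3·4H2O, THF/H2O, 20 °C; minor diastereomers removed by chromatography
Reagents that add atoms: sodium perborate (NaBO3, used as the tetrahydrate), [Na+].[O-]OB=O
Why: Proposed new method: an intermolecular, enantioselective copper-catalysed borylative aldol reaction in which the ligated Cu–Bpin species (from CuCl, NaOtBu and B2pin2) inserts methyl acrylate much faster than it attacks the hindered β,β-disubstituted dienoate or the aldehyde carbonyl, the resulting (Z)-O-bound copper enolate adds to aldehyde 14 through a chair Zimmerman–Traxler transition state (12,13-syn) with the ferrocenyl bisphosphine choosing the aldehyde face (12S,13R), B2pin2 turns over the copper aldolate to give 17, and perborate then converts C–B into C–O with retention; the closest known reaction types are the copper-catalysed reductive aldol reaction of acrylates (hydride in place of boryl) and the intramolecular copper-catalysed borylative aldol cyclisation.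

Step 6
Reactants: 18 dimethyl (2E,4Z,7S,12S,13R)-12-hydroxy-13-(hydroxymethyl)-3,5,7-trimethyltetradeca-2,4-dienedioate
Product: 19 (2E,4Z,7S,12S,13R)-12-hydroxy-13-(hydroxymethyl)-3,5,7-trimethyltetradeca-2,4-dienedioic acid
Conditions: LiOH·H2O (6 equiv), THF/MeOH/H2O, 0 → 40 °C; then 1 M HCl to pH 3, 0 °C
Reagents that add atoms: lithium hydroxide, [Li+].[OH-]
Why: Saponification of both methyl esters, in which the C14 ester is cleaved fast at 0 °C and the resulting carboxylate protects C13 against epimerisation and retro-aldol cleavage while the slower conjugated C1 ester is hydrolysed at 40 °C.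

Step 7
Reactants: 19 (2E,4Z,7S,12S,13R)-12-hydroxy-13-(hydroxymethyl)-3,5,7-trimethyltetradeca-2,4-dienedioic acid
Product: 20 (2E,4S,5R,7S,12S,13R)-4,5-epoxy-12-hydroxy-13-(hydroxymethyl)-3,5,7-trimethyltetradec-2-enedioic acid
Conditions: L-fructose-derived Shi ketone (1,2:4,5-di-O-isopropylidene-β-L-erythro-2,3-hexodiulo-2,6-pyranose, 30 mol %), KHSO5 (as Oxone, 2KHSO5·KHSO4·K2SO4), K2CO3, Bu4NHSO4 (cat.), MeCN/dimethoxymethane/aq Na2EDTA, pH 10.5, 0 °C; then NaH2PO4 to pH 4 at 0 °C, EtOAc extraction
Reagents that add atoms: potassium peroxymonosulfate (KHSO5), [K+].[O-]S(=O)(=O)OO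
Why: Shi asymmetric epoxidation by a chiral dioxirane, in which the electron-rich trisubstituted 4,5-alkene reacts in preference to the carboxylate-conjugated 2,3-alkene, oxygen transfer is stereospecific so the 4Z geometry gives the oxirane with C3 and C6 cis, and the spiro transition state of the L-series ketone (C4–H in the hindered quadrant) delivers oxygen to the face that gives 4S,5R, closing the only ring by C–O bond formation.

**Compound list**
1 | (R)-3-bromo-2-methylpropan-1-ol | OC[C@@H](C)CBr | starting material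
2 | 2-(3-chloropropyl)-1,3-dioxolane | ClCCCC1OCCO1 | starting material
3 | [3-(1,3-dioxolan-2-yl)propyl]magnesium chloride (formed in the flask) | Cl[Mg]CCCC1OCCO1 | intermediate
4 | chloromagnesium (2R)-3-bromo-2-methylpropan-1-olate (formed in the flask) | Cl[Mg]OC[C@@H](C)CBr | intermediate
5 | (2S)-6-(1,3-dioxolan-2-yl)-2-methylhexan-1-ol | OC[C@@H](C)CCCCC1OCCO1 | intermediate
6 | 2-[(5S)-6-bromo-5-methylhexyl]-1,3-dioxolane | BrC[C@@H](C)CCCCC1OCCO1 | intermediate
7 | propyne | CC#C | starting material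
8 | methyl but-2-ynoate | CC#CC(=O)OC | starting material
9 | [(2S)-6-(1,3-dioxolan-2-yl)-2-methylhexyl]magnesium bromide (formed in the flask) | Br[Mg]C[C@@H](C)CCCCC1OCCO1 | intermediate
10 | [(2S)-6-(1,3-dioxolan-2-yl)-2-methylhexyl]copper, MgBr2 complex (formed in the flask) | [Cu]C[C@@H](C)CCCCC1OCCO1 | intermediate
11 | [(1Z,4S)-8-(1,3-dioxolan-2-yl)-2,4-dimethyloct-1-en-1-yl]copper (formed in the flask) | [Cu]/C=C(/C)C[C@@H](C)CCCCC1OCCO1 | intermediate
12 | methyl (2Z,4Z,7S)-2-cuprio-11-(1,3-dioxolan-2-yl)-3,5,7-trimethylundeca-2,4-dienoate (formed in the flask) | COC(=O)/C([Cu])=C(\C)/C=C(/C)C[C@@H](C)CCCCC1OCCO1 | intermediate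
13 | methyl (2E,4Z,7S)-11-(1,3-dioxolan-2-yl)-3,5,7-trimethylundeca-2,4-dienoate | COC(=O)/C=C(\C)/C=C(/C)C[C@@H](C)CCCCC1OCCO1 | intermediate
14 | methyl (2E,4Z,7S)-3,5,7-trimethyl-12-oxododeca-2,4-dienoate | COC(=O)/C=C(\C)/C=C(/C)C[C@@H](C)CCCCC=O | intermediate
15 | methyl acrylate | C=CC(=O)OC | starting material
16 | bis(pinacolato)diboron | CC1(C)OB(OC1(C)C)B1OC(C)(C)C(C)(C)O1 | starting material
17 | dimethyl (2E,4Z,7S,12S,13R)-3,5,7-trimethyl-12-[(4,4,5,5-tetramethyl-1,3,2-dioxaborolan-2-yl)oxy]-13-[(4,4,5,5-tetramethyl-1,3,2-dioxaborolan-2-yl)methyl]tetradeca-2,4-dienedioate (formed in the flask) | COC(=O)/C=C(\C)/C=C(/C)C[C@@H](C)CCCC[C@H](OB1OC(C)(C)C(C)(C)O1)[C@@H](CB1OC(C)(C)C(C)(C)O1)C(=O)OC | intermediate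
18 | dimethyl (2E,4Z,7S,12S,13R)-12-hydroxy-13-(hydroxymethyl)-3,5,7-trimethyltetradeca-2,4-dienedioate | COC(=O)/C=C(\C)/C=C(/C)C[C@@H](C)CCCC[C@H](O)[C@@H](CO)C(=O)OC | intermediate
19 | (2E,4Z,7S,12S,13R)-12-hydroxy-13-(hydroxymethyl)-3,5,7-trimethyltetradeca-2,4-dienedioic acid | OC(=O)/C=C(\C)/C=C(/C)C[C@@H](C)CCCC[C@H](O)[C@@H](CO)C(=O)O | intermediate
20 | (2E,4S,5R,7S,12S,13R)-4,5-epoxy-12-hydroxy-13-(hydroxymethyl)-3,5,7-trimethyltetradec-2-enedioic acid (CNP0468463.2) | C/C(=C\C(=O)O)[C@@H]1O[C@]1(C)C[C@@H](C)CCCC[C@H](O)[C@@H](CO)C(=O)O | target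

**Step count**
Total steps: 7. Longest linear sequence: 7 (from 1 to 20).

**Three steps most likely to fail, with fallbacks**

Step 5 (the proposed new borylative aldol). The risks are 1,2-borylation of the aldehyde, oligomerisation of the acrylate, and insufficient syn or enantio control. The fallback uses known chemistry, sets out from aldehyde 14 and comes back at diacid 19. The acyl oxazolidinone (4R)-4-benzyl-3-{3-[(4-methoxyphenyl)methoxy]propanoyl}-1,3-oxazolidin-2-one F3 is made in one operation from (R)-4-benzyloxazolidin-2-one and 3-[(4-methoxybenzyl)oxy]propanoic acid (pivaloyl chloride, Et3N, LiCl, THF). Its dibutylboron enolate (Bu2BOTf, iPr2NEt, CH2Cl2, −78 → 0 °C) undergoes an Evans syn-aldol reaction with 14. This gives methyl (2E,4Z,7S,12S,13R)-13-[(4R)-4-benzyl-2-oxo-1,3-oxazolidine-3-carbonyl]-12-hydroxy-14-[(4-methoxyphenyl)methoxy]-3,5,7-trimethyltetradeca-2,4-dienoate F4, with the (R)-auxiliary setting 12S,13R. DDQ in wet CH2Cl2 at pH 7 removes the 4-methoxybenzyl group to give methyl (2E,4Z,7S,12S,13R)-13-[(4R)-4-benzyl-2-oxo-1,3-oxazolidine-3-carbonyl]-12,14-dihydroxy-3,5,7-trimethyltetradeca-2,4-dienoate F5. LiOH/H2O2 (THF/H2O, 0 °C) followed by LiOH in aqueous MeOH at 40 °C cleaves the auxiliary and the C1 methyl ester and delivers 19.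

Step 3 (double carbocupration). The risk is that the alkenylcopper adds slowly, or with loss of geometry, to the β-substituted ynoate. The fallback sets out from bromide 6 and comes back at dienoate 13. 6 is taken through 9, 10 and 11 as before, and 11 is quenched with I2 at −78 °C to give 2-[(5S,7Z)-8-iodo-5,7-dimethyloct-7-en-1-yl]-1,3-dioxolane F1 with retention. Separately, methyl (2Z)-3-(4,4,5,5-tetramethyl-1,3,2-dioxaborolan-2-yl)but-2-enoate F2 is made in one step from 8 and 16 by copper-catalysed syn-hydroboration (CuCl, Xantphos, NaOtBu, MeOH, THF). Suzuki–Miyaura coupling of F1 with F2 (Pd(PPh3)4, aq K3PO4, THF, 50 °C) proceeds with retention at both alkenes and gives 13.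

Step 7 (epoxidation of the unprotected diacid). The risks are partitioning of the dicarboxylate, lower facial selectivity on the Z-trisubstituted alkene, and loss of the acid-labile vinyl oxirane on acidification. The fallback sets out from diester 18 and comes back at target 20. 18 is epoxidised as the neutral ester with the same L-series ketone under the standard biphasic conditions to give dimethyl (2E,4S,5R,7S,12S,13R)-4,5-epoxy-12-hydroxy-13-(hydroxymethyl)-3,5,7-trimethyltetradec-2-enedioate F6. Both methyl esters are then cleaved under near-neutral conditions with Me3SnOH (1,2-dichloroethane, 70 °C; cold dilute HCl wash) to give 20.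

**Further compounds**
F1 | step 3 | 2-[(5S,7Z)-8-iodo-5,7-dimethyloct-7-en-1-yl]-1,3-dioxolane | I/C=C(/C)C[C@@H](C)CCCCC1OCCO1
F2 | step 3 | methyl (2Z)-3-(4,4,5,5-tetramethyl-1,3,2-dioxaborolan-2-yl)but-2-enoate | COC(=O)/C=C(\C)B1OC(C)(C)C(C)(C)O1
F3 | step 5 | (4R)-4-benzyl-3-{3-[(4-methoxyphenyl)methoxy]propanoyl}-1,3-oxazolidin-2-one | O=C1OC[C@@H](Cc2ccccc2)N1C(=O)CCOCc1ccc(OC)cc1
F4 | step 5 | methyl (2E,4Z,7S,12S,13R)-13-[(4R)-4-benzyl-2-oxo-1,3-oxazolidine-3-carbonyl]-12-hydroxy-14-[(4-methoxyphenyl)methoxy]-3,5,7-trimethyltetradeca-2,4-dienoate | COC(=O)/C=C(\C)/C=C(/C)C[C@@H](C)CCCC[C@H](O)[C@@H](COCc1ccc(OC)cc1)C(=O)N1C(=O)OC[C@H]1Cc1ccccc1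
F5 | step 5 | methyl (2E,4Z,7S,12S,13R)-13-[(4R)-4-benzyl-2-oxo-1,3-oxazolidine-3-carbonyl]-12,14-dihydroxy-3,5,7-trimethyltetradeca-2,4-dienoate | COC(=O)/C=C(\C)/C=C(/C)C[C@@H](C)CCCC[C@H](O)[C@@H](CO)C(=O)N1C(=O)OC[C@H]1Cc1ccccc1
F6 | step 7 | dimethyl (2E,4S,5R,7S,12S,13R)-4,5-epoxy-12-hydroxy-13-(hydroxymethyl)-3,5,7-trimethyltetradec-2-enedioate | COC(=O)/C=C(\C)[C@@H]1O[C@]1(C)C[C@@H](C)CCCC[C@H](O)[C@@H](CO)C(=O)OC
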